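the same everywhere: starting material 0.38 M; initiator 19 mM; radical scavenger 0.76 mM
- maple: coupling partner 0.41 M (fed, over 6.0 h); run made earlier; the fed solution adds 0.50 times the starting volume
- alder: coupling partner 1 M (fed, over 6.0 h); run made earlier; the fed solution adds 0.50 times the starting volume
- alpha: coupling partner 0.340 M (fed, over 6.0 h); the fed solution adds 0.50 times the starting volume; time 6.0 h
- zeta: coupling partner 0.680 M (fed, over 6.0 h); the fed solution adds 0.50 times the starting volume; time 6.0 h

- maple (time / h: starting material / %, target / %): 0.250: 98.6, 0.6; 0.833: 98.7, 0.5; 1.33: 97.6, 2.9; 2.50: 91.4, 5.1; 3.00: 87.9, 7.3; 4.00: 81.5, 7.9
- alder (time / h: starting material / %, target / %): 0.667: 98.3, 0.7; 1.33: 93.4, 3.0; 2.00: 86.9, 8.4; 3.00: 74.9, 16.2; 4.00: 64.4, 24.8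

(scatter of a reading: 1 percentage point)

- percent here means starting material units held: one ended chains A counts as two
- what is said of by-product includes idle adduct
- amounts are per litre of the starting volume; all of the dose is in the solution fed
- steps under discussion: initiator -> 2 initiating radical; starting material + initiating radical -> capped initiator + first chain carrier; coupling partner + first chain carrier -> target + second chain carrier; starting material + second chain carrier -> by-product + first chain carrier; first chain carrier -> ended carrier; 2 first chain carrier -> ended chains A; 2 second chain carrier -> ended chains B; starting material + by-product <-> idle adduct; first chain carrier + radical scavenger -> ended chains C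
- what has gone from starting material into another species counts as reacted, even if it can come back

* part of the starting material that has reacted at the end, alpha
* part of the starting material that has reacted at the end, zeta
* what raising the concentration of coupling partner from its lowest to its highest value here does to the part of the starting material that has reacted (changes below 5 percentage points count as none) (it falls / no change / it rises)

1. I started by counting equivalents. Each target costs one coupling partner, so alpha, charged with less coupling partner than starting material, has coupling partner as its limiting reagent, and its charge allows target up to 89.5% of the starting material. Zeta is charged with 1.79 equivalents.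

2. I tested this rule of thumb on the maple run at 4.00 h. The target reading then stood for 0.0300 M, while 0.273 M of coupling partner had been fed, a ratio of 0.110. Target had therefore taken less of the coupling partner than was fed, so the equivalents rule had not come into play, and the rate with [coupling partner] had to be read instead.

3. I compared the two earlier runs at that same time. Alder had 2.44 times the dose of maple but 1.92 times the reacted starting material. The exponent linking these two ratios was 0.734. This is the dose order, the apparent order of the reacted part in the coupling partner charged, at equal time. It is a reading with the scatter of its readings, and it is less than one.

4. Zeta has 2.00 times the dose of alpha, so, carrying the order read at 4.00 h over to the end, I expected a ratio of reacted parts of 1.66.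

5. The forecast gave 25% for alpha and 39% for zeta, a ratio of 1.56, which is lower than mine. It said it rises, on the ground that “Target scales roughly with the partner dose”.

6. Alpha gave 24.9% and zeta 43.2%, so it rises, by 18 percentage points across the doses.

    initiator → 2 initiating radical (k = 2.90 × 10⁻⁵ s⁻¹)
    starting material + initiating radical → capped initiator + first chain carrier (k = 18100 M⁻¹ s⁻¹)
    coupling partner + first chain carrier → target + second chain carrier (k = 391 M⁻¹ s⁻¹)
    starting material + second chain carrier → by-product + first chain carrier (k = 5090 M⁻¹ s⁻¹)
    first chain carrier → ended carrier (k = 11.7 s⁻¹)
    2 first chain carrier → ended chains A (k = 3.00 × 10⁶ M⁻¹ s⁻¹)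
    2 second chain carrier → ended chains B (k = 4.00 × 10⁷ M⁻¹ s⁻¹)
    starting material + by-product ⇌ idle adduct, settled at all times (K = 2.40 M⁻¹)
    first chain carrier + radical scavenger → ended chains C (k = 2.94 × 10⁵ M⁻¹ s⁻¹)

Zeta ended with 82.8% of its coupling partner free, more than the 57% of its starting material. The reacted parts of zeta and alpha stood in a ratio of 1.73, against 1.66 from the dose order. A neighbour flask, like zeta but with 0.95 M of starting material, had 0.716 equiv of coupling partner instead of 1.79. The dose order was read at 0.38 M of starting material, so using it on that ratio of equivalents went beyond its reading; it gave 22.1% for the neighbour flask, which itself gave 20.9%.

The data stem from a simulated flask with constants of no real substance.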